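Ring C is built, not bought. Its pattern (bridge carbon on C1', ethylene chain on C2', free OH on C4', OMe on C6', H on C3' and C5') is that of an acylated resorcinol monomethyl ether. The C1'–C6' and C2'–C3' bonds are therefore disconnected to an alkyne (C1'–C2') and a ketene acetal diene (C3'–C6'), with the future CH2 bridge serving as the ketone that activates the alkyne. One cycloaddition–aromatization closes ring C and sets the OMe/OH pair without selective protection. The precursor is an ynone whose carbonyl carries the ring A–B aryl group and whose alkyne carries the ring D ethylene chain.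

Key step: step 15

Assumption: the target has no stereocentre, so no stereocontrol is needed (the carbinol centres of 18 and 26 are racemic and are removed again), and 4,4-dimethoxybut-3-en-2-one is taken as a catalogue compound.

Step 1
Reactants: 1 vanillin
Product: 2 3-methoxy-4-(triisopropylsilyloxy)benzaldehyde
Conditions: TIPSCl, imidazole, DMF, rt
Reagents that add atoms: triisopropylsilyl chloride, CC(C)[Si](Cl)(C(C)C)C(C)C
Why: Imidazole-promoted O-silylation of the phenol should give a bulky aryl silyl ether that tolerates the later organolithium, hydride and acid steps and does not direct ortho-lithiation.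

Step 2
Reactants: 2 3-methoxy-4-(triisopropylsilyloxy)benzaldehyde
Product: 3 [3-methoxy-4-(triisopropylsilyloxy)phenyl]methanol
Conditions: NaBH4, MeOH, 0 °C
Reagents that add atoms: none
Why: Borohydride reduction of an aromatic aldehyde should give the benzylic alcohol without touching the aryl silyl ether.

Step 3
Reactants: 3 [3-methoxy-4-(triisopropylsilyloxy)phenyl]methanol
Product: 4 [3-methoxy-4-(triisopropylsilyloxy)benzyl]triphenylphosphonium bromide
Conditions: PPh3·HBr, MeCN, 60 °C
Reagents that add atoms: triphenylphosphine hydrobromide, Br.c1ccc(cc1)P(c1ccccc1)c1ccccc1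
Why: Electron-rich benzylic alcohols are converted directly into benzylphosphonium salts by triphenylphosphine hydrobromide (substitution via the benzylic bromide), and the hindered TIPS ether should survive the weakly acidic salt.

Step 4
Reactants: 5 3-hydroxy-5-methoxybenzaldehyde
Product: 6 3-methoxy-5-(methoxymethoxy)benzaldehyde
Conditions: MOMCl, i-Pr2NEt, CH2Cl2, 0 °C to rt
Reagents that add atoms: chloromethyl methyl ether, COCCl
Why: O-Alkylation of the phenol with MOMCl under amine base installs the acetal that later directs ortho-lithiation and falls off in the acidic deoxygenation step.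

Step 5
Reactants: 4 [3-methoxy-4-(triisopropylsilyloxy)benzyl]triphenylphosphonium bromide; 6 3-methoxy-5-(methoxymethoxy)benzaldehyde
Product: 8 ring A–B stilbene (E/Z mixture), via benzylidene phosphorane 7 (not isolated)
Conditions: NaHMDS, THF, −78 to 0 °C; then 6, 0 °C to rt
Reagents that add atoms: none
Why: Wittig olefination of the semi-stabilized benzylidene ylide with the aromatic aldehyde should give the stilbene, whose geometry is irrelevant because the double bond is hydrogenated next.

Step 6
Reactants: 8 ring A–B stilbene (E/Z mixture)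
Product: 9 ring A–B bibenzyl
Conditions: H2 (1 atm), 10% Pd/C, EtOAc, rt
Reagents that add atoms: none
Why: Heterogeneous catalytic hydrogenation saturates the stilbene double bond while the aryl ethers, the MOM acetal and the silyl ether are inert.

Step 7
Reactants: 9 ring A–B bibenzyl
Product: 11 ring A–B aldehyde, via C4-lithiated bibenzyl 10 (not isolated)
Conditions: n-BuLi, THF, 0 °C; DMF, 0 °C to rt; H2O
Reagents that add atoms: N,N-dimethylformamide, CN(C)C=O
Why: Directed ortho-metalation should occur at the ring B carbon flanked by OMe and OMOM (the most acidic arene C–H, activated by both groups, while the TIPS-shielded ring A is not lithiated), and formylation of the aryllithium with DMF follows.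

Step 8
Reactants: 12 dihydroferulic acid
Product: 13 methyl 3-(4-hydroxy-3-methoxyphenyl)propanoate
Conditions: MeOH, cat. H2SO4, reflux
Reagents that add atoms: methanol, CO
Why: Fischer esterification in excess methanol should give the methyl ester cleanly.

Step 9
Reactants: 13 methyl 3-(4-hydroxy-3-methoxyphenyl)propanoate
Product: 14 methyl 3-[3-methoxy-4-(triisopropylsilyloxy)phenyl]propanoate
Conditions: TIPSCl, imidazole, DMF, rt
Reagents that add atoms: triisopropylsilyl chloride, CC(C)[Si](Cl)(C(C)C)C(C)C
Why: Imidazole-promoted O-silylation of the phenol gives ring D the same protecting group as ring A, so both fall in one final step.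

Step 10
Reactants: 14 methyl 3-[3-methoxy-4-(triisopropylsilyloxy)phenyl]propanoate
Product: 15 3-[3-methoxy-4-(triisopropylsilyloxy)phenyl]propanal
Conditions: DIBAL-H, CH2Cl2, −78 °C; Rochelle salt
Reagents that add atoms: none
Why: DIBAL-H half-reduction of the methyl ester at −78 °C should stop at the aldehyde because the tetrahedral aluminium hemiacetal persists until work-up.

Step 11
Reactants: 15 3-[3-methoxy-4-(triisopropylsilyloxy)phenyl]propanal
Product: 16 [4-(but-3-yn-1-yl)-2-methoxyphenoxy]triisopropylsilane
Conditions: TMSCHN2, LDA (commercial solution), THF, −78 °C; then 15, −78 °C to rt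
Reagents that add atoms: trimethylsilyldiazomethane, C[Si](C)(C)C=[N+]=[N-]
Why: Colvin-type one-carbon homologation (Peterson-type addition–elimination of lithiated trimethylsilyldiazomethane, loss of N2 and 1,2-hydrogen shift of the alkylidene carbene) should give the terminal alkyne under non-protic conditions that spare the aryl silyl ether.

Step 12
Reactants: 16 [4-(but-3-yn-1-yl)-2-methoxyphenoxy]triisopropylsilane; 11 ring A–B aldehyde
Product: 18 propargylic alcohol (racemic), via lithium acetylide 17 (not isolated)
Conditions: n-BuLi, THF, −78 °C; then 11, −78 to 0 °C; H2O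
Reagents that add atoms: none
Why: 1,2-Addition of the slim lithium acetylide to the di-ortho-substituted benzaldehyde should give the carbinol as a racemate, and its centre is removed by the next oxidation.

Step 13
Reactants: 18 propargylic alcohol (racemic)
Product: 19 ynone
Conditions: activated MnO2, CH2Cl2, rt
Reagents that add atoms: none
Why: Manganese dioxide oxidizes the doubly activated (benzylic and propargylic) alcohol to the ynone under neutral conditions that leave the MOM and silyl ethers intact.

Step 14
Reactants: 20 4,4-dimethoxybut-3-en-2-one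
Product: 22 1,1-dimethoxy-3-(trimethylsilyloxy)buta-1,3-diene, via lithium dienolate 21 (not isolated)
Conditions: LDA (commercial solution), THF, −78 °C; TMSCl, −78 °C to rt; filtered and distilled under argon
Reagents that add atoms: chlorotrimethylsilane, C[Si](C)(C)Cl
Why: Kinetic deprotonation of the acetyl methyl group and O-silylation of the cross-conjugated enolate (silyl enol ether formation) should give the electron-rich diene, which is used at once because it is moisture-sensitive.

Step 15
Reactants: 19 ynone; 22 1,1-dimethoxy-3-(trimethylsilyloxy)buta-1,3-diene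
Product: 25 diaryl ketone (ring C formed; C4'-OH free), via cyclohexadiene cycloadduct 23 (not isolated), via aryl trimethylsilyl ether 24 (not isolated)
Conditions: 22 (3 equiv), toluene, 90 °C, sealed tube; then 0.5 M HCl, THF, 0 °C
Reagents that add atoms: none
Why: The electron-rich diene and the electron-poor ynone should combine in a concerted but asynchronous, normal-electron-demand [4+2] cycloaddition in which bonding between the diene CH2 terminus and the alkyne β-carbon runs ahead of bonding between the ketene acetal carbon and the α-carbon. The closest known reaction type is the Diels–Alder benzannulation of 1,1-dialkoxy-3-silyloxybutadienes with acetylenic ketones and esters, an established entry to acyl resorcinol monoethers. Ring C is closed as a six-membered carbocycle by this intermolecular cycloaddition, which forms C2'–C3' and C1'–C6' together; the 1,4-cyclohexadiene 23 then expels methanol to give arene 24, whose labile aryl TMS ether is hydrolysed in the mild acidic work-up that MOM and TIPS ethers tolerate. No stereocentre is created. The step needs regioselectivity, secured by the polarization of the ynone (electrophilic β-carbon bearing the chain) matched with the largest HOMO coefficient at the diene CH2, and chemoselectivity for C≡C over C=O, secured by the two ortho alkoxy groups of ring B that shield the carbonyl. The OMe at C6' and the OH at C4' are thus fixed by the diene itself.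

Step 16
Reactants: 25 diaryl ketone (ring C formed; C4'-OH free)
Product: 26 diarylmethanol (racemic)
Conditions: LiAlH4 (excess), THF, 0 to 50 °C; Rochelle salt; used crude
Reagents that add atoms: none
Why: Hydride reduction with LiAlH4, a small and strong donor chosen because the carbonyl is flanked by four ortho substituents and sits para to a phenoxide, should give the carbinol as a racemate whose centre disappears in step 17, with MOM and TIPS ethers stable to the reagent.

Step 17
Reactants: 26 diarylmethanol (racemic)
Product: 27 bis-TIPS diarylmethane (ring B and ring C phenols free)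
Conditions: Et3SiH (10 equiv), TFA (10 equiv), CH2Cl2, 0 °C
Reagents that add atoms: none
Why: In this ionic hydrogenation TFA ionizes the doubly benzylic, oxygen-stabilized carbinol and excess triethylsilane delivers hydride to the diarylmethyl cation, while the same acid cleaves the MOM acetal, the silane reduces the methoxymethyl cation, and the aryl TIPS ethers survive the short cold exposure.

Step 18
Reactants: 27 bis-TIPS diarylmethane (ring B and ring C phenols free)
Product: 28 target CNP0079000.0
Conditions: TBAF, AcOH, THF, 0 °C to rt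
Reagents that add atoms: none
Why: Fluoride-mediated cleavage of the two aryl silyl ethers (driven by Si–F bond formation), buffered with acetic acid to keep the electron-rich polyphenol from base-promoted air oxidation, should release the target.

Compound list
1 | vanillin (4-hydroxy-3-methoxybenzaldehyde) | COc1cc(C=O)ccc1O | starting material
2 | 3-methoxy-4-(triisopropylsilyloxy)benzaldehyde | COc1cc(C=O)ccc1O[Si](C(C)C)(C(C)C)C(C)C | intermediate
3 | [3-methoxy-4-(triisopropylsilyloxy)phenyl]methanol | COc1cc(CO)ccc1O[Si](C(C)C)(C(C)C)C(C)C | intermediate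
4 | [3-methoxy-4-(triisopropylsilyloxy)benzyl]triphenylphosphonium bromide | COc1cc(C[P+](c2ccccc2)(c2ccccc2)c2ccccc2)ccc1O[Si](C(C)C)(C(C)C)C(C)C.[Br-] | intermediate
5 | 3-hydroxy-5-methoxybenzaldehyde | O=Cc1cc(O)cc(OC)c1 | starting material
6 | 3-methoxy-5-(methoxymethoxy)benzaldehyde | COCOc1cc(C=O)cc(OC)c1 | intermediate
7 | [3-methoxy-4-(triisopropylsilyloxy)benzylidene]triphenylphosphorane (not isolated) | COc1cc(C=P(c2ccccc2)(c2ccccc2)c2ccccc2)ccc1O[Si](C(C)C)(C(C)C)C(C)C | intermediate
8 | ring A–B stilbene: 1-methoxy-3-(methoxymethoxy)-5-{2-[3-methoxy-4-(triisopropylsilyloxy)phenyl]ethenyl}benzene, E/Z mixture | COCOc1cc(C=Cc2ccc(O[Si](C(C)C)(C(C)C)C(C)C)c(OC)c2)cc(OC)c1 | intermediate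
9 | ring A–B bibenzyl: 1-methoxy-3-(methoxymethoxy)-5-{2-[3-methoxy-4-(triisopropylsilyloxy)phenyl]ethyl}benzene | COCOc1cc(CCc2ccc(O[Si](C(C)C)(C(C)C)C(C)C)c(OC)c2)cc(OC)c1 | intermediate
10 | C4-lithiated bibenzyl: aryllithium of 9 with Li on the ring B carbon between OMe and OMOM (not isolated) | [Li]c1c(OC)cc(CCc2ccc(O[Si](C(C)C)(C(C)C)C(C)C)c(OC)c2)cc1OCOC | intermediate
11 | ring A–B aldehyde: 2-methoxy-6-(methoxymethoxy)-4-{2-[3-methoxy-4-(triisopropylsilyloxy)phenyl]ethyl}benzaldehyde | COCOc1cc(CCc2ccc(O[Si](C(C)C)(C(C)C)C(C)C)c(OC)c2)cc(OC)c1C=O | intermediate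
12 | dihydroferulic acid, 3-(4-hydroxy-3-methoxyphenyl)propanoic acid | COc1cc(CCC(=O)O)ccc1O | starting material
13 | methyl 3-(4-hydroxy-3-methoxyphenyl)propanoate | COC(=O)CCc1ccc(O)c(OC)c1 | intermediate
14 | methyl 3-[3-methoxy-4-(triisopropylsilyloxy)phenyl]propanoate | COC(=O)CCc1ccc(O[Si](C(C)C)(C(C)C)C(C)C)c(OC)c1 | intermediate
15 | 3-[3-methoxy-4-(triisopropylsilyloxy)phenyl]propanal | O=CCCc1ccc(O[Si](C(C)C)(C(C)C)C(C)C)c(OC)c1 | intermediate
16 | ring D butyne: [4-(but-3-yn-1-yl)-2-methoxyphenoxy]triisopropylsilane | C#CCCc1ccc(O[Si](C(C)C)(C(C)C)C(C)C)c(OC)c1 | intermediate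
17 | lithium acetylide of 16 (not isolated) | [Li]C#CCCc1ccc(O[Si](C(C)C)(C(C)C)C(C)C)c(OC)c1 | intermediate
18 | propargylic alcohol, racemic: 1-{2-methoxy-6-(methoxymethoxy)-4-[2-(3-methoxy-4-triisopropylsilyloxyphenyl)ethyl]phenyl}-5-(3-methoxy-4-triisopropylsilyloxyphenyl)pent-2-yn-1-ol | COCOc1cc(CCc2ccc(O[Si](C(C)C)(C(C)C)C(C)C)c(OC)c2)cc(OC)c1C(O)C#CCCc1ccc(O[Si](C(C)C)(C(C)C)C(C)C)c(OC)c1 | intermediate
19 | ynone: 1-{2-methoxy-6-(methoxymethoxy)-4-[2-(3-methoxy-4-triisopropylsilyloxyphenyl)ethyl]phenyl}-5-(3-methoxy-4-triisopropylsilyloxyphenyl)pent-2-yn-1-one | COCOc1cc(CCc2ccc(O[Si](C(C)C)(C(C)C)C(C)C)c(OC)c2)cc(OC)c1C(=O)C#CCCc1ccc(O[Si](C(C)C)(C(C)C)C(C)C)c(OC)c1 | intermediate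
20 | 4,4-dimethoxybut-3-en-2-one | COC(OC)=CC(C)=O | starting material
21 | lithium dienolate of 20 (not isolated) | [Li]OC(=C)C=C(OC)OC | intermediate
22 | 1,1-dimethoxy-3-(trimethylsilyloxy)buta-1,3-diene | COC(OC)=CC(=C)O[Si](C)(C)C | intermediate
23 | cyclohexa-1,4-diene cycloadduct: ring C as 6,6-dimethoxy-4-(trimethylsilyloxy)cyclohexa-1,4-diene bearing the aroyl group on C1 and the ring D ethylene chain on C2 (not isolated) | COCOc1cc(CCc2ccc(O[Si](C(C)C)(C(C)C)C(C)C)c(OC)c2)cc(OC)c1C(=O)C1=C(CCc2ccc(O[Si](C(C)C)(C(C)C)C(C)C)c(OC)c2)CC(O[Si](C)(C)C)=CC1(OC)OC | intermediate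
24 | aryl trimethylsilyl ether of 25 at C4' (not isolated) | COCOc1cc(CCc2ccc(O[Si](C(C)C)(C(C)C)C(C)C)c(OC)c2)cc(OC)c1C(=O)c1c(CCc2ccc(O[Si](C(C)C)(C(C)C)C(C)C)c(OC)c2)cc(O[Si](C)(C)C)cc1OC | intermediate
25 | diaryl ketone: {4-hydroxy-2-methoxy-6-[2-(3-methoxy-4-triisopropylsilyloxyphenyl)ethyl]phenyl}{2-methoxy-6-(methoxymethoxy)-4-[2-(3-methoxy-4-triisopropylsilyloxyphenyl)ethyl]phenyl}methanone | COCOc1cc(CCc2ccc(O[Si](C(C)C)(C(C)C)C(C)C)c(OC)c2)cc(OC)c1C(=O)c1c(CCc2ccc(O[Si](C(C)C)(C(C)C)C(C)C)c(OC)c2)cc(O)cc1OC | intermediate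
26 | diarylmethanol, racemic: the secondary alcohol obtained from 25 by C=O to CH(OH) | COCOc1cc(CCc2ccc(O[Si](C(C)C)(C(C)C)C(C)C)c(OC)c2)cc(OC)c1C(O)c1c(CCc2ccc(O[Si](C(C)C)(C(C)C)C(C)C)c(OC)c2)cc(O)cc1OC | intermediate
27 | bis-TIPS diarylmethane: the target with both guaiacyl phenols (rings A and D) as triisopropylsilyl ethers | COc1cc(CCc2cc(O)c(Cc3c(CCc4ccc(O[Si](C(C)C)(C(C)C)C(C)C)c(OC)c4)cc(O)cc3OC)c(OC)c2)ccc1O[Si](C(C)C)(C(C)C)C(C)C | intermediate
28 | CNP0079000.0 (achiral) | COc1cc(CCc2cc(O)c(Cc3c(CCc4ccc(O)c(OC)c4)cc(O)cc3OC)c(OC)c2)ccc1O | target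

Total step count: 18.
Longest linear sequence: 12 steps (1, 2, 3, 5, 6, 7, 12, 13, 15, 16, 17, 18; from vanillin).

Steps most likely to fail

Step 15. The cycloaddition at the β-alkyl, sterically shielded ynone may be too slow, so that thermal or hydrolytic decay of the diene, or its conjugate addition without ring closure, outruns the benzannulation. The fallback moves the annulation to a smaller, more electrophilic dienophile and forms the bridge bond by aryllithium addition. It sets out from alkyne 16 and bibenzyl 9 and comes back at 27. Acetylide 17 is formylated with DMF to the ynal 5-[3-methoxy-4-(triisopropylsilyloxy)phenyl]pent-2-ynal F1. Heating F1 with diene 22 and mild acidic work-up should give, by the same regiochemical pairing, the ring C–D aldehyde 4-hydroxy-2-methoxy-6-{2-[3-methoxy-4-(triisopropylsilyloxy)phenyl]ethyl}benzaldehyde F2. MOMCl and i-Pr2NEt convert it into the MOM ether 2-methoxy-4-(methoxymethoxy)-6-{2-[3-methoxy-4-(triisopropylsilyloxy)phenyl]ethyl}benzaldehyde F3. Addition of aryllithium 10 (from 9, as in step 7) gives the bis-MOM diarylmethanol F4. Under the conditions of step 17 it loses both MOM groups and the carbinol oxygen to give 27.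

Step 16. Hydride delivery to a carbonyl shielded by four ortho substituents and deactivated by the para-phenoxide may stall, and forcing it may begin to strip silyl ethers. The fallback removes the phenoxide by changing the protecting-group pattern. It sets out from 25 and comes back at 28. TIPSCl and imidazole give the tris-TIPS diaryl ketone F5. LiAlH4 in THF reduces it to the tris-TIPS diarylmethanol F6. Et3SiH and TFA give the tris-TIPS diarylmethane with the ring B phenol free F7. TBAF buffered with AcOH then removes all three silyl groups to give 28.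

Step 17. The long-lived diarylmethyl cation may be captured by ring D in a seven-membered Friedel–Crafts closure before hydride transfer. The acid may also cleave or alkylate the very electron-rich diarylmethane through MOM-derived electrophiles. The fallback avoids cations altogether. It sets out from 26 and comes back at 28. NaBH4 in hot aqueous NaOH/EtOH lets the ring C phenoxide expel hydroxide to a para-quinone methide that borohydride reduces; the hot alkali also cleaves the aryl TIPS ethers (completed with TBAF if needed). The product is the ring B MOM ether of the target F8. HCl in MeOH at rt then transfers the MOM group to the solvent and gives 28.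

Further compounds
F1 | step 15 | 5-[3-methoxy-4-(triisopropylsilyloxy)phenyl]pent-2-ynal | O=CC#CCCc1ccc(O[Si](C(C)C)(C(C)C)C(C)C)c(OC)c1
F2 | step 15 | 4-hydroxy-2-methoxy-6-{2-[3-methoxy-4-(triisopropylsilyloxy)phenyl]ethyl}benzaldehyde | O=Cc1c(CCc2ccc(O[Si](C(C)C)(C(C)C)C(C)C)c(OC)c2)cc(O)cc1OC
F3 | step 15 | 2-methoxy-4-(methoxymethoxy)-6-{2-[3-methoxy-4-(triisopropylsilyloxy)phenyl]ethyl}benzaldehyde | O=Cc1c(CCc2ccc(O[Si](C(C)C)(C(C)C)C(C)C)c(OC)c2)cc(OCOC)cc1OC
F4 | step 15 | bis-MOM diarylmethanol (26 with the C4' hydroxyl as MOM ether), racemic | COCOc1cc(CCc2ccc(O[Si](C(C)C)(C(C)C)C(C)C)c(OC)c2)cc(OC)c1C(O)c1c(CCc2ccc(O[Si](C(C)C)(C(C)C)C(C)C)c(OC)c2)cc(OCOC)cc1OC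
F5 | step 16 | tris-TIPS diaryl ketone (25 with the C4' hydroxyl as TIPS ether) | COCOc1cc(CCc2ccc(O[Si](C(C)C)(C(C)C)C(C)C)c(OC)c2)cc(OC)c1C(=O)c1c(CCc2ccc(O[Si](C(C)C)(C(C)C)C(C)C)c(OC)c2)cc(O[Si](C(C)C)(C(C)C)C(C)C)cc1OC
F6 | step 16 | tris-TIPS diarylmethanol, racemic | COCOc1cc(CCc2ccc(O[Si](C(C)C)(C(C)C)C(C)C)c(OC)c2)cc(OC)c1C(O)c1c(CCc2ccc(O[Si](C(C)C)(C(C)C)C(C)C)c(OC)c2)cc(O[Si](C(C)C)(C(C)C)C(C)C)cc1OC
F7 | step 16 | tris-TIPS diarylmethane with the ring B phenol free | COc1cc(CCc2cc(O)c(Cc3c(CCc4ccc(O[Si](C(C)C)(C(C)C)C(C)C)c(OC)c4)cc(O[Si](C(C)C)(C(C)C)C(C)C)cc3OC)c(OC)c2)ccc1O[Si](C(C)C)(C(C)C)C(C)C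
F8 | step 17 | ring B MOM ether of the target | COCOc1cc(CCc2ccc(O)c(OC)c2)cc(OC)c1Cc1c(CCc2ccc(O)c(OC)c2)cc(O)cc1OC
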